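## Retrosynthetic overview

1. The exocyclic C=C between ring A and the hydrindane is cut last: Horner–Wittig olefination of (S)-4-bromo-3,3-dimethylcyclohexanone with a hydrindane carrying C1–CH2P(O)Ph2.
2. Key disconnection: C1–C2 of the cyclopentane ring. The ketyl radical anion of a C2 aldehyde (carbonyl carbon acting as nucleophile) adds to C1 of an alkenylphosphine oxide; this sets C1 and C2 and leaves the phosphorus handle.
3. Cyclohexane ring of the hydrindane: the C3a–C7a bond is made by cyclisation of an enantiopure bromonium ion (from a vicinal bromochloride) onto a silyl dienol ether; the C7 carbinol comes from methyl addition to the resulting ketone.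
4. Ring A: the same bromochloride-to-bromonium logic starting from prenol, closed onto an alkynylsilane.
5. Order of ring formation: cyclohexane ring of the hydrindane, then its cyclopentane ring (key step); ring A is made separately and joined last.

Assumption: hydrindane positions are numbered C1–C7a as in the systematic name of the target, ring A is the bromodimethylcyclohexylidene ring, and the chiral ligand of steps 2 and 9 is used as the enantiomer that delivers the (2S)-bromides.

## Route

Step 1
Reactants: 1 pent-1-en-4-yne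
Product: 3 (2E)-3-methylhexa-2,5-dien-1-ol, via alkenylalane 2 (not isolated)
Conditions: AlMe3 (2 equiv), Cp2ZrCl2 (20 mol %), CH2Cl2, 0 °C to rt; then n-BuLi, (CH2O)n, THF, −78 °C to rt
Reagents that add atoms: trimethylaluminium C[Al](C)C; paraformaldehyde (as formaldehyde) C=O
Why: Negishi zirconium-catalysed carboalumination adds methyl and aluminium syn across the terminal alkyne (Al on the terminal carbon) much faster than across the isolated alkene, and the alanate formed with n-BuLi is hydroxymethylated by formaldehyde with retention, so the trisubstituted alkene is E.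

Step 2
Reactants: 3 (2E)-3-methylhexa-2,5-dien-1-ol
Product: 4 (2S,3R)-2-bromo-3-chloro-3-methylhex-5-en-1-ol
Conditions: NBS (1.1 equiv), ClTi(OiPr)3 (1.1 equiv), tridentate salicylaldimine–amino alcohol ligand (single enantiomer, 20 mol %), hexanes, −20 °C
Reagents that add atoms: N-bromosuccinimide BrN1C(=O)CCC1=O; chlorotitanium triisopropoxide CC(C)O[Ti](Cl)(OC(C)C)OC(C)C
Why: Titanium-alkoxide-directed catalytic enantioselective bromochlorination of an allylic alcohol: the ligated titanium alkoxide controls the face on which NBS forms the bromonium ion and chloride opens it anti at the tertiary carbon (Markovnikov), which sets the secondary bromide (S, the future C4) and, through anti addition to the E alkene, the tertiary chloride (R), while the unactivated terminal alkene does not react.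

Step 3
Reactants: 5 diphenyl(prop-2-en-1-yl)phosphine oxide; 6 but-3-en-2-one
Product: 7 (3E)-5-(diphenylphosphoryl)pent-3-en-2-one
Conditions: second-generation Grubbs catalyst (C46H65Cl2N2PRu, 3 mol %), 6 (3 equiv), CH2Cl2, 40 °C
Reagents that add atoms: none
Why: Olefin cross-metathesis of a terminal alkene with an electron-poor enone partner gives the E enone because secondary metathesis equilibrates to the more stable isomer.

Step 4
Reactants: 4 (2S,3R)-2-bromo-3-chloro-3-methylhex-5-en-1-ol; 7 (3E)-5-(diphenylphosphoryl)pent-3-en-2-one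
Product: 11 [(1E,3Z,7S,8R)-7-bromo-4-{[tert-butyl(dimethyl)silyl]oxy}-8-chloro-8-methylundeca-1,3,10-trien-1-yl](diphenyl)phosphine oxide, via triflate 8 (not isolated), via dilithio dianion 9 (not isolated), via lithium dienolate 10 (not isolated)
Conditions: 4, Tf2O (1.1 equiv), 2,6-lutidine, CH2Cl2, −78 °C, rapid silica filtration; separately 7, LiN(iPr)2 (2.1 equiv), THF, −78 to −20 °C; crude 8 added at −78 °C; then TBSOTf (1.2 equiv), −78 to 0 °C
Reagents that add atoms: tert-butyldimethylsilyl trifluoromethanesulfonate CC(C)(C)[Si](C)(C)OS(=O)(=O)C(F)(F)F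
Why: Dianion alkylation of the acetoacetate-dianion type: the last-formed, least stabilised methyl carbanion of 9 displaces the primary triflate by SN2 (no stereocentre is touched), and the remaining phosphoryl-stabilised dienolate is silylated on oxygen to the extended silyl dienol ether that serves as the cyclisation terminator.

Step 5
Reactants: 11 [(1E,3Z,7S,8R)-7-bromo-4-{[tert-butyl(dimethyl)silyl]oxy}-8-chloro-8-methylundeca-1,3,10-trien-1-yl](diphenyl)phosphine oxide
Product: 12 (2S,3S,4S)-4-bromo-2-[(E)-2-(diphenylphosphoryl)ethenyl]-3-methyl-3-(prop-2-en-1-yl)cyclohexan-1-one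
Conditions: TiCl4 (2.2 equiv), 2,6-di-tert-butylpyridine (0.2 equiv), CH2Cl2, −78 °C
Reagents that add atoms: none
Why: Bromonium-initiated cation–olefin cyclisation run as a Lewis-acid tert-alkylation of a silyl enol ether: TiCl4 abstracts the tertiary chloride with anchimeric assistance from the neighbouring bromine, and the resulting enantiopure bromonium ion is opened anti at C3a by the α-carbon of the dienol ether through a chair transition state, which places Br equatorial, the C3a methyl axial and the alkenyl group on C7a equatorial (the α-keto centre C7a can also equilibrate to this isomer), so C4 controls C3a and C7a.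

Step 6
Reactants: 12 (2S,3S,4S)-4-bromo-2-[(E)-2-(diphenylphosphoryl)ethenyl]-3-methyl-3-(prop-2-en-1-yl)cyclohexan-1-one
Product: 13 (1R,2S,3S,4S)-4-bromo-2-[(E)-2-(diphenylphosphoryl)ethenyl]-1,3-dimethyl-3-(prop-2-en-1-yl)cyclohexan-1-ol
Conditions: MeMgBr (3 equiv), CeCl3 (3 equiv), THF, −78 °C
Reagents that add atoms: methylmagnesium bromide C[Mg]Br
Why: Organocerium 1,2-addition (CeCl3 suppresses enolisation of the acidic α-position and conjugate addition to the alkenylphosphine oxide): axial attack is blocked by the 1,3-diaxial C3a methyl, so methyl enters equatorially and the tertiary alcohol is axial (the future 7R centre).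

Step 7
Reactants: 13 (1R,2S,3S,4S)-4-bromo-2-[(E)-2-(diphenylphosphoryl)ethenyl]-1,3-dimethyl-3-(prop-2-en-1-yl)cyclohexan-1-ol
Product: 14 2-[(1S,2S,3R,6S)-6-bromo-2-[(E)-2-(diphenylphosphoryl)ethenyl]-3-hydroxy-1,3-dimethylcyclohexyl]acetaldehyde
Conditions: OsO4 (2 mol %), NaIO4 (3 equiv), 2,6-lutidine, dioxane–H2O (3:1), rt
Reagents that add atoms: sodium periodate NaIO4 (oxygen relayed by OsO4) [Na+].[O-]I(=O)(=O)=O
Why: Lemieux–Johnson oxidative cleavage: electrophilic OsO4 dihydroxylates the electron-rich monosubstituted alkene in preference to the electron-poor alkenylphosphine oxide and periodate cleaves the diol to the aldehyde, with no stereocentre affected.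

Step 8
Reactants: 14 2-[(1S,2S,3R,6S)-6-bromo-2-[(E)-2-(diphenylphosphoryl)ethenyl]-3-hydroxy-1,3-dimethylcyclohexyl]acetaldehyde
Product: 15 {[(1S,2R,3aS,4S,7R,7aS)-4-bromo-2,7-dihydroxy-3a,7-dimethyloctahydro-1H-inden-1-yl]methyl}(diphenyl)phosphine oxide
Conditions: SmI2 (2.5 equiv), t-BuOH (2 equiv), THF, −78 °C
Reagents that add atoms: none
Why: Proposed new method: SmI2 reduces the aldehyde to a ketyl radical anion, so that the normally electrophilic carbonyl carbon C2 attacks as a nucleophilic radical the electrophilic β-carbon C1 of the alkenylphosphine oxide in a 5-exo-trig ring closure, and the α-phosphoryl radical is reduced and protonated by t-BuOH; C1 follows from the A(1,3)-minimised rotamer in which H-7a eclipses the alkene (the CH2P(O)Ph2 arm ends cis to H-7a, away from the C7 substituents), and the C2 oxygen is expected syn to that arm because the oxophilic trivalent samarium of the ketyl is chelated by the P=O group and avoids the axial C3a methyl; the closest known reaction type is the SmI2 ketyl–olefin cyclisation onto acrylates and vinyl sulfones, which usually gives the anti isomer when no chelating group is present.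

Step 9
Reactants: 16 3-methylbut-2-en-1-ol
Product: 17 (2S)-2-bromo-3-chloro-3-methylbutan-1-ol
Conditions: NBS (1.1 equiv), ClTi(OiPr)3 (1.1 equiv), the same ligand enantiomer as in step 2 (20 mol %), hexanes, −20 °C
Reagents that add atoms: N-bromosuccinimide BrN1C(=O)CCC1=O; chlorotitanium triisopropoxide CC(C)O[Ti](Cl)(OC(C)C)OC(C)C
Why: The same titanium-mediated enantioselective bromochlorination of an allylic alcohol: face-selective bromonium formation and Markovnikov chloride opening give the secondary bromide that becomes the only stereocentre of ring A (S).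

Step 10
Reactants: 17 (2S)-2-bromo-3-chloro-3-methylbutan-1-ol; 18 trimethyl(prop-1-yn-1-yl)silane
Product: 21 [(5S)-5-bromo-6-chloro-6-methylhept-1-yn-1-yl](trimethyl)silane, via triflate 19 (not isolated), via lithio alkyne 20 (not isolated)
Conditions: 17, Tf2O (1.1 equiv), 2,6-lutidine, CH2Cl2, −78 °C, rapid silica filtration; separately 18, n-BuLi, THF, −78 to 0 °C; crude 19 added at −78 °C
Reagents that add atoms: none
Why: SN2 propargylation: the lithiated silylpropyne reacts at its propargylic carbon with the primary triflate, the bromide-bearing stereocentre is not involved, and the silyl group later steers the ring closure.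

Step 11
Reactants: 21 [(5S)-5-bromo-6-chloro-6-methylhept-1-yn-1-yl](trimethyl)silane
Product: 23 (4S)-4-bromo-3,3-dimethylcyclohexan-1-one, via silyl enol ether 22 (not isolated)
Conditions: (CF3)2CHOH, 0 °C to rt; then 1 M HCl, THF, rt
Reagents that add atoms: water O
Why: Solvolytic bromonium generation followed by cation–alkyne cyclisation: in the ionising, weakly nucleophilic solvent the tertiary chloride leaves with anchimeric assistance from bromine, the alkynylsilane attacks the tertiary end of the bromonium ion through its silicon-bearing carbon (6-endo, the vinyl cation is β-stabilised by silicon), solvent capture gives 22 and acid hydrolysis with protodesilylation gives the ketone, the C–Br bond never being broken so that the S configuration is kept.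

Step 12
Reactants: 15 {[(1S,2R,3aS,4S,7R,7aS)-4-bromo-2,7-dihydroxy-3a,7-dimethyloctahydro-1H-inden-1-yl]methyl}(diphenyl)phosphine oxide; 23 (4S)-4-bromo-3,3-dimethylcyclohexan-1-one
Product: 26 (1S,2R,3aS,4S,7R,7aS)-4-bromo-1-{(E)-[(4S)-4-bromo-3,3-dimethylcyclohexylidene]methyl}-3a,7-dimethyloctahydro-1H-indene-2,7-diol, via trilithio phosphine oxide 24 (not isolated), via alkoxide adduct 25 (not isolated)
Conditions: 15, LiN(iPr)2 (3.3 equiv), THF, −78 to −40 °C; 23, −78 °C; then KOt-Bu (1.2 equiv), −78 to 0 °C; NH4Cl work-up; chromatography on AgNO3-impregnated silica to remove the Z isomer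
Reagents that add atoms: none
Why: Horner–Wittig olefination: the lithiated phosphine oxide adds to the ketone from the equatorial direction and potassium alkoxide formation triggers stereospecific syn elimination of diphenylphosphinate, so the alkene geometry is fixed by the relative configuration of the two new centres in the adduct (25 is the isomer that gives E), the E isomer being expected to predominate only modestly because the bulky hydrindanyl group avoids the ring CH2 flanked by the quaternary carbon.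

## Compound list

1 | pent-1-en-4-yne | C#CCC=C | starting material
2 | dimethyl[(1E)-2-methylpenta-1,4-dien-1-yl]alumane | C=CC/C(C)=C/[Al](C)C | intermediate
3 | (2E)-3-methylhexa-2,5-dien-1-ol | C=CC/C(C)=C/CO | intermediate
4 | (2S,3R)-2-bromo-3-chloro-3-methylhex-5-en-1-ol | C=CC[C@@](C)(Cl)[C@@H](Br)CO | intermediate
5 | diphenyl(prop-2-en-1-yl)phosphine oxide | C=CCP(=O)(c1ccccc1)c1ccccc1 | starting material
6 | but-3-en-2-one | CC(=O)C=C | starting material
7 | (3E)-5-(diphenylphosphoryl)pent-3-en-2-one | CC(=O)/C=C/CP(=O)(c1ccccc1)c1ccccc1 | intermediate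
8 | (2S,3R)-2-bromo-3-chloro-3-methylhex-5-en-1-yl trifluoromethanesulfonate | C=CC[C@@](C)(Cl)[C@@H](Br)COS(=O)(=O)C(F)(F)F | intermediate
9 | dilithium dianion of 7 (deprotonated at C1 and C5, drawn as the C1 carbanion of the (2Z,4E)-dienolate) | [Li+].[Li+].[CH2-]/C([O-])=C/C=C/P(=O)(c1ccccc1)c1ccccc1 | intermediate
10 | lithium (1E,3Z,7S,8R)-7-bromo-8-chloro-1-(diphenylphosphoryl)-8-methylundeca-1,3,10-trien-4-olate | [Li+].C=CC[C@@](C)(Cl)[C@@H](Br)CC/C([O-])=C/C=C/P(=O)(c1ccccc1)c1ccccc1 | intermediate
11 | [(1E,3Z,7S,8R)-7-bromo-4-{[tert-butyl(dimethyl)silyl]oxy}-8-chloro-8-methylundeca-1,3,10-trien-1-yl](diphenyl)phosphine oxide | C=CC[C@@](C)(Cl)[C@@H](Br)CC/C(O[Si](C)(C)C(C)(C)C)=C/C=C/P(=O)(c1ccccc1)c1ccccc1 | intermediate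
12 | (2S,3S,4S)-4-bromo-2-[(E)-2-(diphenylphosphoryl)ethenyl]-3-methyl-3-(prop-2-en-1-yl)cyclohexan-1-one | C=CC[C@]1(C)[C@@H](Br)CCC(=O)[C@H]1/C=C/P(=O)(c2ccccc2)c2ccccc2 | intermediate
13 | (1R,2S,3S,4S)-4-bromo-2-[(E)-2-(diphenylphosphoryl)ethenyl]-1,3-dimethyl-3-(prop-2-en-1-yl)cyclohexan-1-ol | C=CC[C@]1(C)[C@@H](Br)CC[C@@](C)(O)[C@H]1/C=C/P(=O)(c2ccccc2)c2ccccc2 | intermediate
14 | 2-[(1S,2S,3R,6S)-6-bromo-2-[(E)-2-(diphenylphosphoryl)ethenyl]-3-hydroxy-1,3-dimethylcyclohexyl]acetaldehyde | O=CC[C@]1(C)[C@@H](Br)CC[C@@](C)(O)[C@H]1/C=C/P(=O)(c2ccccc2)c2ccccc2 | intermediate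
15 | {[(1S,2R,3aS,4S,7R,7aS)-4-bromo-2,7-dihydroxy-3a,7-dimethyloctahydro-1H-inden-1-yl]methyl}(diphenyl)phosphine oxide | O=P(C[C@@H]2[C@H](O)C[C@]3(C)[C@@H](Br)CC[C@@](C)(O)[C@@H]23)(c1ccccc1)c1ccccc1 | intermediate
16 | 3-methylbut-2-en-1-ol (prenol) | CC(C)=CCO | starting material
17 | (2S)-2-bromo-3-chloro-3-methylbutan-1-ol | OC[C@H](Br)C(C)(C)Cl | intermediate
18 | trimethyl(prop-1-yn-1-yl)silane | CC#C[Si](C)(C)C | starting material
19 | (2S)-2-bromo-3-chloro-3-methylbutyl trifluoromethanesulfonate | O=S(=O)(OC[C@H](Br)C(C)(C)Cl)C(F)(F)F | intermediate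
20 | [3-(trimethylsilyl)prop-2-yn-1-yl]lithium | [Li]CC#C[Si](C)(C)C | intermediate
21 | [(5S)-5-bromo-6-chloro-6-methylhept-1-yn-1-yl](trimethyl)silane | C[Si](C)(C)C#CCC[C@H](Br)C(C)(C)Cl | intermediate
22 | {(5S)-5-bromo-2-[(1,1,1,3,3,3-hexafluoropropan-2-yl)oxy]-6,6-dimethylcyclohex-1-en-1-yl}(trimethyl)silane | CC1(C)C([Si](C)(C)C)=C(OC(C(F)(F)F)C(F)(F)F)CC[C@@H]1Br | intermediate
23 | (4S)-4-bromo-3,3-dimethylcyclohexan-1-one | CC1(C)CC(=O)CC[C@@H]1Br | intermediate
24 | trilithium salt of 15 (C2 and C7 alkoxides, α-phosphoryl carbanion) | [Li+].[Li+].[Li+].O=P([CH-][C@@H]2[C@H]([O-])C[C@]3(C)[C@@H](Br)CC[C@@](C)([O-])[C@@H]23)(c1ccccc1)c1ccccc1 | intermediate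
25 | trilithium trialkoxide of [(R)-[(1R,4S)-4-bromo-1-hydroxy-3,3-dimethylcyclohexyl][(1S,2R,3aS,4S,7R,7aS)-4-bromo-2,7-dihydroxy-3a,7-dimethyloctahydro-1H-inden-1-yl]methyl](diphenyl)phosphine oxide | [Li+].[Li+].[Li+].O=P(c1ccccc1)(c1ccccc1)[C@H]([C@@H]2[C@H]([O-])C[C@]3(C)[C@@H](Br)CC[C@@](C)([O-])[C@@H]23)[C@]4([O-])CC(C)(C)[C@@H](Br)CC4 | intermediate
26 | (1S,2R,3aS,4S,7R,7aS)-4-bromo-1-{(E)-[(4S)-4-bromo-3,3-dimethylcyclohexylidene]methyl}-3a,7-dimethyloctahydro-1H-indene-2,7-diol | CC1(C)C/C(=C/[C@@H]2[C@H](O)C[C@]3(C)[C@@H](Br)CC[C@@](C)(O)[C@@H]23)CC[C@@H]1Br | target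

## Step count and risks

Total steps: 12. Longest linear sequence: 8 steps (steps 1, 2, 4, 5, 6, 7, 8, 12); steps 3 and 9–11 are side branches.

The three steps most likely to fail:

**Step 8 (key ring closure, C2 configuration).** The ketyl may add with the usual anti preference and give the C2 epimer. The fallback sets out from 14 and accepts the anti cyclisation product {[(1S,2S,3aS,4S,7R,7aS)-4-bromo-2,7-dihydroxy-3a,7-dimethyloctahydro-1H-inden-1-yl]methyl}(diphenyl)phosphine oxide F1. Its secondary alcohol is inverted by a Mitsunobu reaction (PPh3, DIAD, 4-nitrobenzoic acid; the tertiary C7 alcohol does not react) to (1S,2R,3aS,4S,7R,7aS)-4-bromo-1-[(diphenylphosphoryl)methyl]-7-hydroxy-3a,7-dimethyloctahydro-1H-inden-2-yl 4-nitrobenzoate F2. Methanolysis with K2CO3 in MeOH then comes back to the route at 15.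

**Step 11 (bromonium closure onto the alkynylsilane).** The alkyne is a weak π-nucleophile, so solvent capture or elimination may win. The fallback sets out from triflate 19, which is used to alkylate the dianion of methyl acetoacetate (NaH, then n-BuLi, THF) to give methyl (6S)-6-bromo-7-chloro-7-methyl-3-oxooctanoate F3. Solvolysis in (CF3)2CHOH closes ring A through the much more nucleophilic enol carbon to methyl (5S)-5-bromo-2-hydroxy-6,6-dimethylcyclohex-1-ene-1-carboxylate F4 (the keto ester drawn as its enol). Krapcho dealkoxycarbonylation (LiCl, wet DMSO, 140 °C) comes back to the route at 23.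

**Step 12 (alkene geometry).** The two ring arms of 23 differ only at the β-position, so the E:Z ratio may be close to 1:1. The fallback sets out from 15 and 23: the coupling is stopped at the lithium alkoxide stage (NH4Cl instead of KOt-Bu) and the β-hydroxy phosphine oxides are separated on silica. The like-configured adduct [(R)-[(1R,4S)-4-bromo-1-hydroxy-3,3-dimethylcyclohexyl][(1S,2R,3aS,4S,7R,7aS)-4-bromo-2,7-dihydroxy-3a,7-dimethyloctahydro-1H-inden-1-yl]methyl](diphenyl)phosphine oxide F5 gives 26 directly by syn elimination with NaH in DMF. The unlike adduct [(S)-[(1R,4S)-4-bromo-1-hydroxy-3,3-dimethylcyclohexyl][(1S,2R,3aS,4S,7R,7aS)-4-bromo-2,7-dihydroxy-3a,7-dimethyloctahydro-1H-inden-1-yl]methyl](diphenyl)phosphine oxide F6 gives under the same conditions the Z olefin (1S,2R,3aS,4S,7R,7aS)-4-bromo-1-{(Z)-[(4S)-4-bromo-3,3-dimethylcyclohexylidene]methyl}-3a,7-dimethyloctahydro-1H-indene-2,7-diol F7. F7 is equilibrated toward the E isomer by reversible thiyl-radical addition (PhSSPh 10 mol %, light) and so also comes back to the route at 26.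

## Further compounds

F1 | step 8 | {[(1S,2S,3aS,4S,7R,7aS)-4-bromo-2,7-dihydroxy-3a,7-dimethyloctahydro-1H-inden-1-yl]methyl}(diphenyl)phosphine oxide | O=P(C[C@@H]2[C@@H](O)C[C@]3(C)[C@@H](Br)CC[C@@](C)(O)[C@@H]23)(c1ccccc1)c1ccccc1
F2 | step 8 | (1S,2R,3aS,4S,7R,7aS)-4-bromo-1-[(diphenylphosphoryl)methyl]-7-hydroxy-3a,7-dimethyloctahydro-1H-inden-2-yl 4-nitrobenzoate | O=P(C[C@@H]2[C@H](OC(=O)c4ccc(cc4)[N+](=O)[O-])C[C@]3(C)[C@@H](Br)CC[C@@](C)(O)[C@@H]23)(c1ccccc1)c1ccccc1
F3 | step 11 | methyl (6S)-6-bromo-7-chloro-7-methyl-3-oxooctanoate | COC(=O)CC(=O)CC[C@H](Br)C(C)(C)Cl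
F4 | step 11 | methyl (5S)-5-bromo-2-hydroxy-6,6-dimethylcyclohex-1-ene-1-carboxylate | COC(=O)C1=C(O)CC[C@H](Br)C1(C)C
F5 | step 12 | [(R)-[(1R,4S)-4-bromo-1-hydroxy-3,3-dimethylcyclohexyl][(1S,2R,3aS,4S,7R,7aS)-4-bromo-2,7-dihydroxy-3a,7-dimethyloctahydro-1H-inden-1-yl]methyl](diphenyl)phosphine oxide | O=P(c1ccccc1)(c1ccccc1)[C@H]([C@@H]2[C@H](O)C[C@]3(C)[C@@H](Br)CC[C@@](C)(O)[C@@H]23)[C@]4(O)CC(C)(C)[C@@H](Br)CC4
F6 | step 12 | [(S)-[(1R,4S)-4-bromo-1-hydroxy-3,3-dimethylcyclohexyl][(1S,2R,3aS,4S,7R,7aS)-4-bromo-2,7-dihydroxy-3a,7-dimethyloctahydro-1H-inden-1-yl]methyl](diphenyl)phosphine oxide | O=P(c1ccccc1)(c1ccccc1)[C@@H]([C@@H]2[C@H](O)C[C@]3(C)[C@@H](Br)CC[C@@](C)(O)[C@@H]23)[C@]4(O)CC(C)(C)[C@@H](Br)CC4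
F7 | step 12 | (1S,2R,3aS,4S,7R,7aS)-4-bromo-1-{(Z)-[(4S)-4-bromo-3,3-dimethylcyclohexylidene]methyl}-3a,7-dimethyloctahydro-1H-indene-2,7-diol | CC1(C)C/C(=C\[C@@H]2[C@H](O)C[C@]3(C)[C@@H](Br)CC[C@@](C)(O)[C@@H]23)CC[C@@H]1Br
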